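**Retrosynthetic overview**
1. The plan rests on ring C, a 2',4'-dihydroxy-6'-alkylbenzoyl ring whose C1' holds the diaryl ketone. C1' and C2' come from naphthoylacetate 10. C3'–C6', with the side chain already on C6', come from alkynyl methyl ketone 15. One Michael–Claisen benzannulation makes C1'–C6' and C2'–C3', so the tetra-ortho-substituted ketone arrives ready-made with 10.
2. Ring D (4-hydroxy-2-pyranone) is cut at C5–C6 and O1–C2, back to arylacetic acid 21 and dioxinone 22. The hydroxyquinone of ring B travels as a 5,6,8-trimethoxy ring and is freed by (NH4)2Ce(NO3)6, then BBr3.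
3. Ring A is closed onto a bought 3,5-dimethoxyphenyl ring B (bond C8a–C1) by cyclodehydration of triacylmethane 4. The C5 oxygen follows by bromination and methoxylation, and the 2-acetyl group is carbomethoxylated to 10.
4. Order of rings: B (bought), A (step 2), C (step 9), D (step 15).

Key step: step 9

Remark: the target has no stereocentre and is made and drawn as the 2-hydroxy-1,4-naphthoquinone and 4-hydroxy-2-pyranone tautomers; compounds 5–27 keep the naphthalene locants of 10 (C1 methyl, C2 acyl, oxygens on C3, C5, C6, C8; ring A = C1–C4/C4a/C8a, ring B = C5–C8/C4a/C8a), ring C is C1'–C6' with C1' on the ketone, and ring D is the pyranone.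

**Step 1**
Reactants: 1 2-(3,5-dimethoxyphenyl)acetic acid; 2 pentane-2,4-dione
Product: 4 3-[(3,5-dimethoxyphenyl)acetyl]pentane-2,4-dione, via acid chloride 3 (not isolated)
Conditions: (COCl)2, DMF (cat.), CH2Cl2, 0 °C to rt, concentrate; then 2, MgCl2, pyridine, CH2Cl2, 0 °C to rt
Reagents that add atoms: oxalyl chloride, O=C(Cl)C(=O)Cl (the chlorine of 3; none of its atoms stay in 4)
Why: C-acylation of a 1,3-diketone under soft enolisation, in which MgCl2 and pyridine direct the acid chloride to carbon, and since both acetyl groups of 4 are alike the next ring closure has a single outcome.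

**Step 2**
Reactants: 4 3-[(3,5-dimethoxyphenyl)acetyl]pentane-2,4-dione
Product: 5 1-(3-hydroxy-6,8-dimethoxy-1-methylnaphthalen-2-yl)ethan-1-one
Conditions: CH3SO3H, CH2Cl2, 0 °C to rt
Reagents that add atoms: none
Why: Acid-catalysed aromatic cyclodehydration (intramolecular Friedel–Crafts hydroxyalkylation, then loss of water), the classical closure of gamma-aryl beta-dicarbonyl compounds to 2-naphthols: the ring carbon ortho to the side chain and para to a methoxy group attacks a protonated acetyl carbonyl in a six-membered closure (C8a–C1), the two ortho positions being equivalent.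

**Step 3**
Reactants: 5 1-(3-hydroxy-6,8-dimethoxy-1-methylnaphthalen-2-yl)ethan-1-one
Product: 6 1-(3,6,8-trimethoxy-1-methylnaphthalen-2-yl)ethan-1-one
Conditions: CH3I, K2CO3, acetone, reflux
Reagents that add atoms: iodomethane, CI
Why: Williamson ether synthesis on the only acidic OH, with a base too weak to alkylate the hindered methyl ketone at carbon.

**Step 4**
Reactants: 6 1-(3,6,8-trimethoxy-1-methylnaphthalen-2-yl)ethan-1-one
Product: 7 1-(5-bromo-3,6,8-trimethoxy-1-methylnaphthalen-2-yl)ethan-1-one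
Conditions: N-bromosuccinimide (1.0 equiv), CH3CN, 0 °C, dark
Reagents that add atoms: N-bromosuccinimide, O=C1CCC(=O)N1Br
Why: Electrophilic aromatic bromination: C5 is an alpha position ortho to the 6-methoxy and para to the 8-methoxy group, so it should react ahead of C4 (one donor only, on the acyl-bearing ring A) and of the flanked beta position C7, while polar conditions in the dark leave the methyl groups alone.

**Step 5**
Reactants: 7 1-(5-bromo-3,6,8-trimethoxy-1-methylnaphthalen-2-yl)ethan-1-one
Product: 8 1-(3,5,6,8-tetramethoxy-1-methylnaphthalen-2-yl)ethan-1-one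
Conditions: NaOCH3, CuBr (10 mol %), CH3OH/DMF, 100 °C
Reagents that add atoms: sodium methoxide, C[O-].[Na+]
Why: Ullmann-type copper-catalysed methoxylation of an aryl bromide, a reaction that tolerates aryl methyl ketones, and here the di-ortho-substituted ketone is also shielded against aldol self-condensation.

**Step 6**
Reactants: 8 1-(3,5,6,8-tetramethoxy-1-methylnaphthalen-2-yl)ethan-1-one; 9 dimethyl carbonate
Product: 10 methyl 3-oxo-3-(3,5,6,8-tetramethoxy-1-methylnaphthalen-2-yl)propanoate
Conditions: NaH (2.5 equiv), 9 (excess), THF, reflux; AcOH quench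
Reagents that add atoms: none
Why: Crossed Claisen condensation (carbomethoxylation of a methyl ketone enolate with a carbonate that cannot enolise), driven by deprotonation of the beta-keto ester as it forms.

**Step 7**
Reactants: 11 but-3-yn-1-ol
Product: 12 (but-3-yn-1-yloxy)(tert-butyl)dimethylsilane
Conditions: t-BuMe2SiCl, imidazole, CH2Cl2, 0 °C to rt
Reagents that add atoms: tert-butyldimethylsilyl chloride, CC(C)(C)[Si](C)(C)Cl
Why: Imidazole-promoted silylation of a primary alcohol, giving an ether that stands up to n-BuLi and to NaOCH3.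

**Step 8**
Reactants: 12 (but-3-yn-1-yloxy)(tert-butyl)dimethylsilane; 13 N-methoxy-N-methylacetamide
Product: 15 6-(tert-butyldimethylsilyloxy)hex-3-yn-2-one, via lithium acetylide 14 (not isolated)
Conditions: n-BuLi, THF, −78 °C; then 13, −78 to 0 °C; poured into cold 1 M HCl
Reagents that add atoms: n-butyllithium, [Li]CCCC (the lithium of 14; none of its atoms stay in 15)
Why: Weinreb ketone synthesis, in which over-addition does not occur, and the acidic quench protonates the released amine so that it cannot add to the ynone.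

**Step 9**
Reactants: 10 methyl 3-oxo-3-(3,5,6,8-tetramethoxy-1-methylnaphthalen-2-yl)propanoate; 15 6-(tert-butyldimethylsilyloxy)hex-3-yn-2-one
Product: 17 {2-[2-(tert-butyldimethylsilyloxy)ethyl]-4,6-dihydroxyphenyl}(3,5,6,8-tetramethoxy-1-methylnaphthalen-2-yl)methanone, via Michael adduct 16 (not isolated)
Conditions: 10, NaOCH3 (1.05 equiv), CH3OH/THF, 0 °C; 15 added slowly; then NaOCH3 (2 equiv), 55 °C; AcOH quench
Reagents that add atoms: none
Why: NaOCH3 turns 10 into its stabilised enolate, whose carbon (the future C1') adds to the alkyne beta carbon C4 of 15 (Michael addition, C1'–C6') to give 16, and because 16 is at once deprotonated to an extended dienolate its C5'=C6' geometry can equilibrate to the isomer in which the acetyl group faces the ester. Proton transfer then gives the methyl ketone enolate, which attacks the ester carbonyl in a 6-(enolendo)-exo-trig Claisen (Dieckmann-type) closure (C2'–C3'); loss of methoxide and double enolisation deliver ring C already aromatic, so no oxidant is needed and no stereocentre is formed. The closest known reaction is the base-mediated Michael–Claisen benzannulation of malonates and beta-keto esters with alkynyl methyl ketones, the direct route to 2,4-dihydroxy-6-alkylbenzoyl compounds. The step needs closure on the ester and not aldol closure on the aryl ketone: the ketone carbon of 10 lies between C1–CH3 and C3–OCH3 of the naphthalene, is twisted out of plane and is shielded on both faces, while the ester carbonyl is open. O-Attack of the dienolate on the ester would give a 2-pyranone, but methoxide reopens it and the irreversible formation of the resorcinolate drains this equilibrium. Slow addition of 15 to the preformed enolate keeps free methoxide away from the propargylic CH2 (C5 of 15) and so holds back loss of silanolate.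

**Step 10**
Reactants: 17 {2-[2-(tert-butyldimethylsilyloxy)ethyl]-4,6-dihydroxyphenyl}(3,5,6,8-tetramethoxy-1-methylnaphthalen-2-yl)methanone
Product: 18 {2-[2-(tert-butyldimethylsilyloxy)ethyl]-4,6-dimethoxyphenyl}(3,5,6,8-tetramethoxy-1-methylnaphthalen-2-yl)methanone
Conditions: CH3I (excess), K2CO3, DMF, rt to 35 °C
Reagents that add atoms: iodomethane, CI
Why: Williamson ether synthesis on both phenols of ring C, run at low temperature so that the 2'-phenoxide does not displace the 3-methoxy group across the ketone (xanthone closure), with the silyl ether stable to carbonate.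

**Step 11**
Reactants: 18 {2-[2-(tert-butyldimethylsilyloxy)ethyl]-4,6-dimethoxyphenyl}(3,5,6,8-tetramethoxy-1-methylnaphthalen-2-yl)methanone
Product: 19 [2-(2-hydroxyethyl)-4,6-dimethoxyphenyl](3,5,6,8-tetramethoxy-1-methylnaphthalen-2-yl)methanone
Conditions: HF·pyridine, THF, 0 °C to rt
Reagents that add atoms: none
Why: Fluoride-driven cleavage of the Si–O bond under conditions that leave aryl methyl ethers and the ketone untouched.

**Step 12**
Reactants: 19 [2-(2-hydroxyethyl)-4,6-dimethoxyphenyl](3,5,6,8-tetramethoxy-1-methylnaphthalen-2-yl)methanone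
Product: 20 2-[3,5-dimethoxy-2-(3,5,6,8-tetramethoxy-1-methyl-2-naphthoyl)phenyl]acetaldehyde
Conditions: Dess–Martin periodinane, CH2Cl2, 0 °C to rt; used at once
Reagents that add atoms: none
Why: Dess–Martin oxidation, a mild two-electron oxidation of the alcohol that stops at the aldehyde and does not touch the electron-rich naphthalene.

**Step 13**
Reactants: 20 2-[3,5-dimethoxy-2-(3,5,6,8-tetramethoxy-1-methyl-2-naphthoyl)phenyl]acetaldehyde
Product: 21 2-[3,5-dimethoxy-2-(3,5,6,8-tetramethoxy-1-methyl-2-naphthoyl)phenyl]acetic acid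
Conditions: NaClO2, NaH2PO4, 2-methyl-2-butene (excess), t-BuOH/H2O, 0 °C to rt
Reagents that add atoms: sodium chlorite, [Na+].[O-]Cl=O
Why: Pinnick oxidation, in which chlorous acid adds to the aldehyde and fragments to the acid while the alkene scavenger takes up hypochlorous acid before it can chlorinate ring B.

**Step 14**
Reactants: 21 2-[3,5-dimethoxy-2-(3,5,6,8-tetramethoxy-1-methyl-2-naphthoyl)phenyl]acetic acid; 22 2,2,6-trimethyl-4H-1,3-dioxin-4-one
Product: 25 6-{3-[3,5-dimethoxy-2-(3,5,6,8-tetramethoxy-1-methyl-2-naphthoyl)phenyl]-2-oxopropyl}-2,2-dimethyl-4H-1,3-dioxin-4-one, via acyl imidazolide 23 (not isolated), via lithium dienolate 24 (not isolated)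
Conditions: 21, 1,1'-carbonyldiimidazole, THF, rt; separately 22 (3 equiv), LiN(SiMe3)2 (3 equiv), THF, −78 °C; solutions combined, −78 to −20 °C; 1 M HCl quench
Reagents that add atoms: 1,1'-carbonyldiimidazole, O=C(n1ccnc1)n1ccnc1 (the imidazolyl group of 23); LiN(SiMe3)2, [Li]N([Si](C)(C)C)[Si](C)(C)C (the lithium of 24); none of their atoms stay in 25
Why: Vinylogous Claisen acylation: the dioxinone dienolate reacts at its gamma carbon with the acyl imidazolide (pyranone C5–C6 bond), the excess dienolate takes up the acidic proton of the product, and the tetra-ortho-substituted diaryl ketone is too shielded to be attacked.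

**Step 15**
Reactants: 25 6-{3-[3,5-dimethoxy-2-(3,5,6,8-tetramethoxy-1-methyl-2-naphthoyl)phenyl]-2-oxopropyl}-2,2-dimethyl-4H-1,3-dioxin-4-one
Product: 27 6-{[3,5-dimethoxy-2-(3,5,6,8-tetramethoxy-1-methyl-2-naphthoyl)phenyl]methyl}-4-hydroxy-2H-pyran-2-one, via acylketene 26 (not isolated)
Conditions: toluene, 110 °C
Reagents that add atoms: none
Why: Thermal retro-hetero-Diels–Alder loss of acetone gives the acylketene, whose delta-keto group enolises and closes through oxygen onto the ketene carbon (six-membered closure, O1–C2), the standard route from keto-dioxinones to 6-substituted 4-hydroxy-2-pyranones.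

**Step 16**
Reactants: 27 6-{[3,5-dimethoxy-2-(3,5,6,8-tetramethoxy-1-methyl-2-naphthoyl)phenyl]methyl}-4-hydroxy-2H-pyran-2-one
Product: 28 6-{2-[(4-hydroxy-2-oxo-2H-pyran-6-yl)methyl]-4,6-dimethoxybenzoyl}-2,7-dimethoxy-5-methylnaphthalene-1,4-dione
Conditions: (NH4)2Ce(NO3)6 (2.2 equiv, added dropwise), CH3CN/H2O, 0 °C
Reagents that add atoms: water, O
Why: Oxidative demethylation of a 1,4-dimethoxyarene by tetravalent cerium: ring B is by far the most easily oxidised part, ring C is deactivated by the ketone, a near-stoichiometric charge at 0 °C should spare the pyranone enol, and any ortho-quinone isomer from the 5,6-dimethoxy pair would give the same hydroxyquinone in step 17.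

**Step 17**
Reactants: 28 6-{2-[(4-hydroxy-2-oxo-2H-pyran-6-yl)methyl]-4,6-dimethoxybenzoyl}-2,7-dimethoxy-5-methylnaphthalene-1,4-dione
Product: 29 2,7-dihydroxy-6-{2,4-dihydroxy-6-[(4-hydroxy-2-oxo-2H-pyran-6-yl)methyl]benzoyl}-5-methylnaphthalene-1,4-dione (CNP0141484.0)
Conditions: BBr3 (excess), CH2Cl2, −78 °C to rt; then H2O
Reagents that add atoms: none
Why: Lewis acid cleavage of methyl ethers with BBr3: three of the four methoxy groups sit next to a carbonyl oxygen and are cleaved with chelation help, the 4'-methoxy group is an ordinary aryl methyl ether, and the pyranone and quinone are only held as borates until hydrolysis.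

**Compound list**
1 | 2-(3,5-dimethoxyphenyl)acetic acid | COc1cc(CC(=O)O)cc(OC)c1 | starting material
2 | pentane-2,4-dione | CC(=O)CC(C)=O | starting material
3 | 2-(3,5-dimethoxyphenyl)acetyl chloride | COc1cc(CC(=O)Cl)cc(OC)c1 | intermediate
4 | 3-[(3,5-dimethoxyphenyl)acetyl]pentane-2,4-dione | COc1cc(CC(=O)C(C(C)=O)C(C)=O)cc(OC)c1 | intermediate
5 | 1-(3-hydroxy-6,8-dimethoxy-1-methylnaphthalen-2-yl)ethan-1-one | CC(=O)c1c(O)cc2cc(OC)cc(OC)c2c1C | intermediate
6 | 1-(3,6,8-trimethoxy-1-methylnaphthalen-2-yl)ethan-1-one | CC(=O)c1c(OC)cc2cc(OC)cc(OC)c2c1C | intermediate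
7 | 1-(5-bromo-3,6,8-trimethoxy-1-methylnaphthalen-2-yl)ethan-1-one | CC(=O)c1c(OC)cc2c(Br)c(OC)cc(OC)c2c1C | intermediate
8 | 1-(3,5,6,8-tetramethoxy-1-methylnaphthalen-2-yl)ethan-1-one | CC(=O)c1c(OC)cc2c(OC)c(OC)cc(OC)c2c1C | intermediate
9 | dimethyl carbonate | COC(=O)OC | starting material
10 | methyl 3-oxo-3-(3,5,6,8-tetramethoxy-1-methylnaphthalen-2-yl)propanoate | Cc1c(C(=O)CC(=O)OC)c(OC)cc2c(OC)c(OC)cc(OC)c12 | intermediate
11 | but-3-yn-1-ol | C#CCCO | starting material
12 | (but-3-yn-1-yloxy)(tert-butyl)dimethylsilane | C#CCCO[Si](C)(C)C(C)(C)C | intermediate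
13 | N-methoxy-N-methylacetamide | CC(=O)N(C)OC | starting material
14 | lithium acetylide of 12 | [Li]C#CCCO[Si](C)(C)C(C)(C)C | intermediate
15 | 6-(tert-butyldimethylsilyloxy)hex-3-yn-2-one | CC(=O)C#CCCO[Si](C)(C)C(C)(C)C | intermediate
16 | methyl 3-[2-(tert-butyldimethylsilyloxy)ethyl]-5-oxo-2-(3,5,6,8-tetramethoxy-1-methyl-2-naphthoyl)hex-3-enoate (equilibrating E/Z mixture, C2 enolised) | Cc1c(C(=O)C(C(=O)OC)C(CCO[Si](C)(C)C(C)(C)C)=CC(C)=O)c(OC)cc2c(OC)c(OC)cc(OC)c12 | intermediate
17 | {2-[2-(tert-butyldimethylsilyloxy)ethyl]-4,6-dihydroxyphenyl}(3,5,6,8-tetramethoxy-1-methylnaphthalen-2-yl)methanone | Cc1c(C(=O)c3c(O)cc(O)cc3CCO[Si](C)(C)C(C)(C)C)c(OC)cc2c(OC)c(OC)cc(OC)c12 | intermediate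
18 | {2-[2-(tert-butyldimethylsilyloxy)ethyl]-4,6-dimethoxyphenyl}(3,5,6,8-tetramethoxy-1-methylnaphthalen-2-yl)methanone | Cc1c(C(=O)c3c(OC)cc(OC)cc3CCO[Si](C)(C)C(C)(C)C)c(OC)cc2c(OC)c(OC)cc(OC)c12 | intermediate
19 | [2-(2-hydroxyethyl)-4,6-dimethoxyphenyl](3,5,6,8-tetramethoxy-1-methylnaphthalen-2-yl)methanone | Cc1c(C(=O)c3c(OC)cc(OC)cc3CCO)c(OC)cc2c(OC)c(OC)cc(OC)c12 | intermediate
20 | 2-[3,5-dimethoxy-2-(3,5,6,8-tetramethoxy-1-methyl-2-naphthoyl)phenyl]acetaldehyde | Cc1c(C(=O)c3c(OC)cc(OC)cc3CC=O)c(OC)cc2c(OC)c(OC)cc(OC)c12 | intermediate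
21 | 2-[3,5-dimethoxy-2-(3,5,6,8-tetramethoxy-1-methyl-2-naphthoyl)phenyl]acetic acid | Cc1c(C(=O)c3c(OC)cc(OC)cc3CC(=O)O)c(OC)cc2c(OC)c(OC)cc(OC)c12 | intermediate
22 | 2,2,6-trimethyl-4H-1,3-dioxin-4-one | CC1=CC(=O)OC(C)(C)O1 | starting material
23 | 1-{[3,5-dimethoxy-2-(3,5,6,8-tetramethoxy-1-methyl-2-naphthoyl)phenyl]acetyl}imidazole | Cc1c(C(=O)c3c(OC)cc(OC)cc3CC(=O)n4ccnc4)c(OC)cc2c(OC)c(OC)cc(OC)c12 | intermediate
24 | lithium 2,2-dimethyl-6-methylidene-1,3-dioxin-4-olate | [Li]OC1=CC(=C)OC(C)(C)O1 | intermediate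
25 | 6-{3-[3,5-dimethoxy-2-(3,5,6,8-tetramethoxy-1-methyl-2-naphthoyl)phenyl]-2-oxopropyl}-2,2-dimethyl-4H-1,3-dioxin-4-one | Cc1c(C(=O)c3c(OC)cc(OC)cc3CC(=O)CC4=CC(=O)OC(C)(C)O4)c(OC)cc2c(OC)c(OC)cc(OC)c12 | intermediate
26 | 6-[3,5-dimethoxy-2-(3,5,6,8-tetramethoxy-1-methyl-2-naphthoyl)phenyl]-3,5-dioxohex-1-en-1-one (acylketene) | Cc1c(C(=O)c3c(OC)cc(OC)cc3CC(=O)CC(=O)C=C=O)c(OC)cc2c(OC)c(OC)cc(OC)c12 | intermediate
27 | 6-{[3,5-dimethoxy-2-(3,5,6,8-tetramethoxy-1-methyl-2-naphthoyl)phenyl]methyl}-4-hydroxy-2H-pyran-2-one | Cc1c(C(=O)c3c(OC)cc(OC)cc3Cc4cc(O)cc(=O)o4)c(OC)cc2c(OC)c(OC)cc(OC)c12 | intermediate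
28 | 6-{2-[(4-hydroxy-2-oxo-2H-pyran-6-yl)methyl]-4,6-dimethoxybenzoyl}-2,7-dimethoxy-5-methylnaphthalene-1,4-dione | Cc1c(C(=O)c2c(OC)cc(OC)cc2Cc2cc(O)cc(=O)o2)c(OC)cc2c1C(=O)C=C(OC)C2=O | intermediate
29 | 2,7-dihydroxy-6-{2,4-dihydroxy-6-[(4-hydroxy-2-oxo-2H-pyran-6-yl)methyl]benzoyl}-5-methylnaphthalene-1,4-dione | Cc1c(C(=O)c2c(O)cc(O)cc2Cc2cc(O)cc(=O)o2)c(O)cc2c1C(=O)C=C(O)C2=O | target

**Step count**
Total step count: 17. Longest linear sequence: 15 (steps 1–6, then 9–17). Steps 7 and 8 form the short branch.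

**Steps most likely to fail**

1. **Step 9.** The base may remove a propargylic proton of the ynone and expel the silyloxy group. The adduct may stay trapped after O-cyclisation. Methoxide may also cleave the aroyl group before the ring closes.
   - The fallback lowers the acceptor to the alkene level and aromatises afterwards. It sets out from 10 and 15 and comes back at 17.
   - Semi-hydrogenation of 15 (H2, Pd/CaCO3 poisoned with Pb(OAc)2, quinoline, EtOAc) should give (Z)-6-(tert-butyldimethylsilyloxy)hex-3-en-2-one F1.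
   - Michael–Claisen condensation of 10 with F1 (NaOCH3, CH3OH, reflux) is the classical dihydroresorcinol synthesis. It should give 4-(3,5,6,8-tetramethoxy-1-methyl-2-naphthoyl)-5-[2-(tert-butyldimethylsilyloxy)ethyl]cyclohexane-1,3-dione F2, whose two stereocentres are lost again.
   - One equivalent of N-bromosuccinimide at −20 °C should brominate the enolic carbon between the two ring carbonyls much faster than any arene position, giving the 2-bromo dione F3.
   - On warming in DMF, F3 loses HBr and tautomerises to 17.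

2. **Step 16.** Tetravalent cerium may also oxidise the enolic 4-hydroxy-2-pyranone by one electron, which would lead to radical coupling or over-oxidation alongside quinone formation.
   - The fallback uses no metal oxidant. It sets out from 27 and comes back at 29, so steps 16 and 17 are both replaced.
   - Exhaustive demethylation of 27 (BBr3, excess, CH2Cl2, −78 °C to rt) should give 6-{[3,5-dihydroxy-2-(3,5,6,8-tetrahydroxy-1-methyl-2-naphthoyl)phenyl]methyl}-4-hydroxy-2H-pyran-2-one F4.
   - The 5,6,8-trihydroxy ring B of F4 should autoxidise when the extract is stirred in air over pH 7 buffer, as 1,2,4-trihydroxynaphthalenes do. This gives the hydroxyquinone 29 directly.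

3. **Step 14.** The basic dienolate may remove the acidic benzylic proton of the acyl imidazolide instead of attacking its carbonyl. That would lead to ketene formation, closure onto the neighbouring ketone oxygen and recovery of acid.
   - The fallback replaces acylation by addition and oxidation. It sets out from aldehyde 20 (with 22) and comes back at 25, so step 13 is skipped.
   - Vinylogous aldol addition of dienolate 24 to 20 (THF, −78 °C) should give racemic 6-{3-[3,5-dimethoxy-2-(3,5,6,8-tetramethoxy-1-methyl-2-naphthoyl)phenyl]-2-hydroxypropyl}-2,2-dimethyl-4H-1,3-dioxin-4-one F5.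
   - Dess–Martin oxidation of F5 (CH2Cl2, rt) removes the new stereocentre and gives 25.

**Further compounds**
F1 | step 9 | (Z)-6-(tert-butyldimethylsilyloxy)hex-3-en-2-one | CC(=O)/C=C\CCO[Si](C)(C)C(C)(C)C
F2 | step 9 | 4-(3,5,6,8-tetramethoxy-1-methyl-2-naphthoyl)-5-[2-(tert-butyldimethylsilyloxy)ethyl]cyclohexane-1,3-dione (racemic, relative configuration not controlled) | Cc1c(C(=O)C3C(=O)CC(=O)CC3CCO[Si](C)(C)C(C)(C)C)c(OC)cc2c(OC)c(OC)cc(OC)c12
F3 | step 9 | 2-bromo-4-(3,5,6,8-tetramethoxy-1-methyl-2-naphthoyl)-5-[2-(tert-butyldimethylsilyloxy)ethyl]cyclohexane-1,3-dione (racemic, configuration not controlled) | Cc1c(C(=O)C3C(=O)C(Br)C(=O)CC3CCO[Si](C)(C)C(C)(C)C)c(OC)cc2c(OC)c(OC)cc(OC)c12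
F4 | step 16 | 6-{[3,5-dihydroxy-2-(3,5,6,8-tetrahydroxy-1-methyl-2-naphthoyl)phenyl]methyl}-4-hydroxy-2H-pyran-2-one | Cc1c(C(=O)c3c(O)cc(O)cc3Cc4cc(O)cc(=O)o4)c(O)cc2c(O)c(O)cc(O)c12
F5 | step 14 | 6-{3-[3,5-dimethoxy-2-(3,5,6,8-tetramethoxy-1-methyl-2-naphthoyl)phenyl]-2-hydroxypropyl}-2,2-dimethyl-4H-1,3-dioxin-4-one (racemic) | Cc1c(C(=O)c3c(OC)cc(OC)cc3CC(O)CC4=CC(=O)OC(C)(C)O4)c(OC)cc2c(OC)c(OC)cc(OC)c12
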